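Numbering: carotenoid numbering is used throughout. Ring A is the epoxycyclohexane C1–C6 (methyls on C1 and C5), the chain runs C7–C15 then C15'–C7', and ring B is the acetoxycyclohexene C1'–C6'.

## The problem

Target 24 is a C40 carotenoid ester. Ring A (3S,5R,6S; 3-hydroxy-5,6-epoxide) is joined through C7H2–C8(=O) to an all-E heptaene (C9 to C9'), which ends in the C8'≡C7' triple bond on ring B (3'R acetate). The chain must be assembled without scrambling seven E double bonds; C9'=C10', next to the alkyne, isomerises easily under iodine or light. Ring B has one stereocentre. Ring A has three, and only C3 can control C5 and C6, from a homoallylic position and in the anti sense, against what a free hydroxyl would direct. The C5–C6 oxirane is β,γ to the C8 ketone, so any enolate at C7 expels the epoxide oxygen; the array will not survive alkoxides or organometallic reagents, and acid converts a free anti 3-hydroxy epoxide into the 3,6-oxide. The oxygens at C3 and C3' must be told apart (one free, one acetylated), although both rings have the same skeleton and the same spatial configuration at C3/C3'.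

The feature the plan rests on: C8 (carbonyl) and C11 are 1,4 across the C9(CH3)=C10 bond. C8–C9(CH3)=C10–C11 plus one oxygen is therefore the ring-opened form of a 3-methylfuran carrying C7 at its 2-position, and the C5=C6 bond of the parent cyclohexene is one methylene away from that furan. In addition, C7H2–C8(=O) is the hydrate of the same enyne (C7'≡C8') found at the other end, so both ends can come from one ring building block.

## Retrosynthesis

**C11=C12.** Target 24 is cut at C11=C12 into the C25 phosphonium salt 21 (ylide 22) and the C15 aldehyde 10. A cut at C9=C10 or C8–C9 would need a carbanion next to, or adding to, the epoxy carbonyl unit. The C11=C12 cut places the whole labile array in a small aldehyde and lets it meet only a delocalised, weakly basic ylide. The precursors have 25 and 15 skeletal carbons instead of 40. The forward reaction must be aldehyde-selective and non-enolising, and the hindered 11Z isomer 23 must revert to all-E.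

**Unveiling ring A and the keto enal (key).** Aldehyde 10 comes from its silyl ether 9. In 9 the C5–C6 oxirane, the C8 ketone and the C11 formyl group are all traced back to furan 7, by epoxidation of C5=C6 and oxidative opening of the furan (via the Z isomer 8) with one oxygen-transfer reagent. Any acylation route to the keto enal would expose a β,γ-epoxy carbonyl compound to carbanions. Here ketone, enal and epoxide appear together under neutral conditions in the last bond-forming operation on the fragment. Compound 7 has one stereocentre, no carbonyl group, and is stable to base and nucleophiles. The forward step needs attack anti to the C3 silyloxy group, no oxidation beyond the enedione, and Z to E equilibration.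

**The furan as a regiospecific alkyne hydrate.** Furan 7 is the cycloisomer (via alkylidenedihydrofuran 6) of the Z dienynol 5. The C11 hydroxyl adds to C8 of the C7≡C8 bond, which puts oxygen on C8 and two hydrogens on C7. This mimics the presumed biosynthetic origin of the 8-oxo group by hydration of a 7,8-triple bond, with the regiochemistry enforced intramolecularly. Attaching a preformed furylmethyl group would need unstable furfuryl reagents. The order cannot be reversed: an alkylidenedihydrofuran next to an oxirane would open it vinylogously, so the furan is made first and the oxidation comes last.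

**One triflate, two enynol isomers.** Compound 5 is cut at C6–C7 into enol triflate 3 and the commercial Z enynol 4 (Sonogashira). The ring B fragment 14 is cut the same way into acetoxy triflate 12 (from 3 via 11) and the E enynol 13. At this point the halves differ only in the geometry of one double bond: E stays an enyne, Z is folded into the furan.

**C25 ylide.** Salt 21 comes from alcohol 20 and aldehyde 19. Aldehyde 19 is cut at C11'=C12' into C15 salt 15 (from 14; ylide 17, Z isomer 18) and the commercial C10 dialdehyde 16, which supplies C12'–C12 with three E bonds in place. The forward step asks for a single condensation on a symmetrical dialdehyde.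

**Ring source.** Triflate 3 comes from silyl ether 2 of (4R,6R)-actinol 1. Its only stereocentre that survives is the later C3/C3', so one chiral-pool ketone fixes both rings. Enolisation is possible in one direction only.

## Roads not taken

**Alternative 1:** the cut most chemists would make keeps the C15 + C10 + C15 olefination skeleton but builds ring A by reagent control.
- Cut and forward key step: triflate 3 is carbonylated and reduced, and Sharpless epoxidation gives the anti epoxy alcohol A1. C7 is homologated, a C9 alkenyl metal is added, and C8 is carried as a carbinol through the olefinations to the C40 8-ol A2, which is oxidised to 24 at the end.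
- Why the chosen plan is better: the epoxide selectivity of A1 is the strength of this route. Against it, the ring A fragment needs about twice as many operations, a C8 stereocentre is created only to be destroyed, and the last step is an oxidation on the complete polyene. In the chosen plan both oxidations are done on a small fragment before any polyene exists.

**Alternative 2:** late biomimetic hydration.
- Cut and forward key step: the C8 oxygen is removed retrosynthetically to give the diyne epoxide A3, to be hydrated at C7≡C8 as the final step.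
- Why the chosen plan is better: A3 has two triple bonds, and the one to be hydrated is propargylic to an oxirane. π-Acids and nucleophiles open such epoxides in the SN2' sense to allenes rather than hydrate them. Nothing in A3 directs oxygen to C8 over C7, and the polyene would not tolerate the acids needed. The chosen plan performs the same hydration intramolecularly, before epoxide and polyene are present.

**Alternative 3:** acylation at C8–C9.
- Cut and forward key step: the N-methoxy-N-methylamide A4 of the ring A acetic acid is treated with a C9 alkenyllithium to give the ketone directly.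
- Why the chosen plan is better: the C7 hydrogens of A4 are acidic and the alkenyllithium is a strong base, so the enolate expels the epoxide oxygen. A4 itself needs the Sharpless sequence plus a one-carbon homologation at a neopentyl centre. The chain would still have to be grown afterwards in the presence of the ketone.

Key step: step 5

Assumption: (4R,6R)-actinol 1 (a commercial building block made from ketoisophorone), both geometric isomers of 3-methylpent-2-en-4-yn-1-ol (4, 13) and the C10 dialdehyde 16 are taken as purchasable.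

## Steps

Step 1
Reactants: 1 (4R,6R)-4-hydroxy-2,2,6-trimethylcyclohexan-1-one
Product: 2 (4R,6R)-2,2,6-trimethyl-4-(triethylsilyloxy)cyclohexan-1-one
Conditions: Et3SiCl, imidazole, DMF, 0 °C to rt
Reagents that add atoms: chlorotriethylsilane, CC[Si](Cl)(CC)CC
Why: Standard silylation of a secondary alcohol; the triethylsilyl ether survives amide bases, palladium coupling and neutral oxidants and is later removed under conditions that spare an oxirane.

Step 2
Reactants: 2 (4R,6R)-2,2,6-trimethyl-4-(triethylsilyloxy)cyclohexan-1-one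
Product: 3 (4R)-2,6,6-trimethyl-4-(triethylsilyloxy)cyclohex-1-en-1-yl trifluoromethanesulfonate
Conditions: LiN(i-Pr)2, THF, −78 °C; then PhNTf2, −78 °C to rt
Reagents that add atoms: N-phenylbis(trifluoromethanesulfonimide), O=S(=O)(N(c1ccccc1)S(=O)(=O)C(F)(F)F)C(F)(F)F
Why: The ketone has an α-hydrogen only at C6 (the later C5), so a single tetrasubstituted enolate forms and is trapped on oxygen as the enol triflate; the C6 stereocentre is erased on purpose and C4 (the later C3/C3') is untouched.

Step 3
Reactants: 3 (4R)-2,6,6-trimethyl-4-(triethylsilyloxy)cyclohex-1-en-1-yl trifluoromethanesulfonate; 4 (2Z)-3-methylpent-2-en-4-yn-1-ol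
Product: 5 (2Z)-3-methyl-5-[(4R)-2,6,6-trimethyl-4-(triethylsilyloxy)cyclohex-1-en-1-yl]pent-2-en-4-yn-1-ol
Conditions: Pd(PPh3)4 (5 mol %), CuI (10 mol %), i-Pr2NH, DMF, rt
Reagents that add atoms: none
Why: Sonogashira coupling of a tetrasubstituted cyclohexenyl triflate with a terminal enyne; the free allylic hydroxyl and the silyl ether are inert and the Z geometry of 4 is carried into 5.

Step 4
Reactants: 5 (2Z)-3-methyl-5-[(4R)-2,6,6-trimethyl-4-(triethylsilyloxy)cyclohex-1-en-1-yl]pent-2-en-4-yn-1-ol
Product: 7 triethyl({(1R)-3,5,5-trimethyl-4-[(3-methylfuran-2-yl)methyl]cyclohex-3-en-1-yl}oxy)silane, via alkylidenedihydrofuran 6 (not isolated)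
Conditions: AgNO3 on silica gel (10 mol %), hexane, rt, dark
Reagents that add atoms: none
Why: Silver-catalysed cycloisomerisation of a (Z)-2-en-4-yn-1-ol: the C11 hydroxyl, held cis to the alkyne, adds 5-exo-dig to the activated C8, and protodemetalation followed by kinetic protonation of 6 at C7 with loss of H11 gives the furan. Oxygen is thus placed on C8 and two hydrogens on C7 with full regiocontrol (a net alkyne hydration), and C5=C6 stays in the ring because the exocyclic isomer would suffer allylic strain against the C1 methyls.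

Step 5
Reactants: 7 triethyl({(1R)-3,5,5-trimethyl-4-[(3-methylfuran-2-yl)methyl]cyclohex-3-en-1-yl}oxy)silane
Product: 9 (2E)-3-methyl-4-oxo-5-[(1S,4S,6R)-2,2,6-trimethyl-4-(triethylsilyloxy)-7-oxabicyclo[4.1.0]heptan-1-yl]pent-2-enal, via (2Z)-keto enal 8 (not isolated)
Conditions: dimethyldioxirane (2.3 equiv, acetone solution), CH2Cl2, −78 to −20 °C; evaporate; then pyridine (0.2 equiv), CH2Cl2, rt, dark
Reagents that add atoms: dimethyldioxirane, CC1(C)OO1
Why: Dimethyldioxirane transfers one oxygen to the electron-rich C8=C9 bond of the furan, whose epoxide opens at once to the cis-enedione 8, and a second equivalent epoxidises the tetrasubstituted C5=C6 bond through a concerted spiro transition state, so C8=O, C11H=O and the oxirane all arise from one neutral reagent whose only by-product is acetone. The closest known reaction types are the dioxirane or peracid oxidation of 2-alkylfurans to (Z)-4-oxo-2-enals and the peracid or dioxirane epoxidation of 3-acyloxy and 3-silyloxy cyclohexene end groups of carotenoids. The only ring closed is the oxirane, by suprafacial oxygen-atom transfer onto C5=C6, which makes it cis-fused and fixes C5 and C6 relative to each other. Their configuration relative to C3 is set by the face of attack: the silylated C3 oxygen cannot deliver the oxidant by hydrogen bonding, and its inductive and steric bias should send the electrophile to the opposite face, giving the 3,5-anti (3S,5R,6S) epoxide as the main isomer, with the syn epimer removed by chromatography here. Chemoselectivity rests on electron demand: the furan and the tetraalkyl alkene are the two nucleophilic π systems, while the C9=C10 bond of the product is flanked by two carbonyl groups and should be inert to a slight excess of oxidant at low temperature. Pyridine then equilibrates 8 to 9 by reversible conjugate addition at C10; the E isomer is favoured because it separates the C8 acyl group from the formyl group. The precursor 7 has one stereocentre and no carbonyl group, whereas 9 carries three stereocentres, the β,γ-epoxy ketone and the enal needed for chain extension.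

Step 6
Reactants: 9 (2E)-3-methyl-4-oxo-5-[(1S,4S,6R)-2,2,6-trimethyl-4-(triethylsilyloxy)-7-oxabicyclo[4.1.0]heptan-1-yl]pent-2-enal
Product: 10 (2E)-5-[(1S,4S,6R)-4-hydroxy-2,2,6-trimethyl-7-oxabicyclo[4.1.0]heptan-1-yl]-3-methyl-4-oxopent-2-enal
Conditions: HF·pyridine, pyridine, THF, 0 °C
Reagents that add atoms: none
Why: Buffered HF·pyridine cleaves a secondary triethylsilyl ether quickly at 0 °C; the excess pyridine keeps the medium too weakly acidic to open the oxirane or to let the freed C3 hydroxyl attack C6.

Step 7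
Reactants: 3 (4R)-2,6,6-trimethyl-4-(triethylsilyloxy)cyclohex-1-en-1-yl trifluoromethanesulfonate
Product: 12 (4R)-4-acetoxy-2,6,6-trimethylcyclohex-1-en-1-yl trifluoromethanesulfonate, via hydroxy triflate 11 (not isolated)
Conditions: pyridinium p-toluenesulfonate (10 mol %), MeOH, rt; evaporate; then Ac2O, pyridine, DMAP (5 mol %), CH2Cl2, rt
Reagents that add atoms: acetic anhydride, CC(=O)OC(C)=O
Why: Acid-catalysed methanolysis of the silyl ether (the enol triflate is acid-stable) and standard acetylation with retention; the ester is put on here so that the two ring oxygens are differentiated before the fragments meet.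

Step 8
Reactants: 12 (4R)-4-acetoxy-2,6,6-trimethylcyclohex-1-en-1-yl trifluoromethanesulfonate; 13 (2E)-3-methylpent-2-en-4-yn-1-ol
Product: 14 (1R)-4-[(3E)-5-hydroxy-3-methylpent-3-en-1-yn-1-yl]-3,5,5-trimethylcyclohex-3-en-1-yl acetate
Conditions: Pd(PPh3)4 (5 mol %), CuI (10 mol %), i-Pr2NH, DMF, rt
Reagents that add atoms: none
Why: The same Sonogashira coupling as in step 3, now with the E enynol, which cannot cyclise and so keeps C7'≡C8' as the enyne of ring B; the acetate is stable to the hindered amine at rt.

Step 9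
Reactants: 14 (1R)-4-[(3E)-5-hydroxy-3-methylpent-3-en-1-yn-1-yl]-3,5,5-trimethylcyclohex-3-en-1-yl acetate
Product: 15 {(2E)-5-[(4R)-4-acetoxy-2,6,6-trimethylcyclohex-1-en-1-yl]-3-methylpent-2-en-4-yn-1-yl}triphenylphosphonium bromide
Conditions: PPh3·HBr, CH2Cl2, rt
Reagents that add atoms: triphenylphosphine hydrobromide, [Br-].c1ccc(cc1)[PH+](c1ccccc1)c1ccccc1
Why: Primary allylic alcohols are converted directly into allylic triphenylphosphonium bromides by PPh3·HBr (ionisation, capture at the primary terminus); the secondary acetate and the enyne are untouched and C9'=C10' stays E.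

Step 10
Reactants: 15 {(2E)-5-[(4R)-4-acetoxy-2,6,6-trimethylcyclohex-1-en-1-yl]-3-methylpent-2-en-4-yn-1-yl}triphenylphosphonium bromide; 16 (2E,4E,6E)-2,7-dimethylocta-2,4,6-trienedial
Product: 19 (1R)-3,5,5-trimethyl-4-[(3E,5E,7E,9E,11E)-3,7,12-trimethyl-13-oxotrideca-3,5,7,9,11-pentaen-1-yn-1-yl]cyclohex-3-en-1-yl acetate, via ylide 17 (not isolated), via (11'Z)-aldehyde 18 (not isolated)
Conditions: 15, NaN(SiMe3)2 (0.98 equiv), THF, −78 °C; add to 16 (3 equiv), THF, −78 to 0 °C; then EtOAc/heptane, 70 °C, dark
Reagents that add atoms: none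
Why: Wittig olefination; the semi-stabilised ylide 17 condenses once with the dialdehyde used in excess, since the product is a less electrophilic vinylogous aldehyde. The new C11'=C12' bond forms as an E/Z mixture and the hindered Z isomer 18 should revert thermally to all-E, while the acetate is not touched by the stoichiometrically consumed amide base.

Step 11
Reactants: 19 (1R)-3,5,5-trimethyl-4-[(3E,5E,7E,9E,11E)-3,7,12-trimethyl-13-oxotrideca-3,5,7,9,11-pentaen-1-yn-1-yl]cyclohex-3-en-1-yl acetate
Product: 20 (1R)-4-[(3E,5E,7E,9E,11E)-13-hydroxy-3,7,12-trimethyltrideca-3,5,7,9,11-pentaen-1-yn-1-yl]-3,5,5-trimethylcyclohex-3-en-1-yl acetate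
Conditions: NaBH4, MeOH/THF, 0 °C
Reagents that add atoms: none
Why: NaBH4 reduces the conjugated aldehyde 1,2 at 0 °C much faster than it attacks a secondary acetate; alkyne and polyene are inert.

Step 12
Reactants: 20 (1R)-4-[(3E,5E,7E,9E,11E)-13-hydroxy-3,7,12-trimethyltrideca-3,5,7,9,11-pentaen-1-yn-1-yl]-3,5,5-trimethylcyclohex-3-en-1-yl acetate
Product: 21 {(2E,4E,6E,8E,10E)-13-[(4R)-4-acetoxy-2,6,6-trimethylcyclohex-1-en-1-yl]-2,7,11-trimethyltrideca-2,4,6,8,10-pentaen-12-yn-1-yl}triphenylphosphonium bromide
Conditions: PPh3·HBr, CH2Cl2, 0 °C to rt, dark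
Reagents that add atoms: triphenylphosphine hydrobromide, [Br-].c1ccc(cc1)[PH+](c1ccccc1)c1ccccc1
Why: The same phosphonium salt formation as in step 9 on a polyenylic alcohol, which ionises even more readily; capture of the phosphine at the terminal carbon keeps the polyene conjugated and gives the all-E salt.

Step 13
Reactants: 21 {(2E,4E,6E,8E,10E)-13-[(4R)-4-acetoxy-2,6,6-trimethylcyclohex-1-en-1-yl]-2,7,11-trimethyltrideca-2,4,6,8,10-pentaen-12-yn-1-yl}triphenylphosphonium bromide; 10 (2E)-5-[(1S,4S,6R)-4-hydroxy-2,2,6-trimethyl-7-oxabicyclo[4.1.0]heptan-1-yl]-3-methyl-4-oxopent-2-enal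
Product: 24 (3S,5R,6S,3'R)-3'-acetoxy-5,6-epoxy-3-hydroxy-7',8'-didehydro-5,6,7,8-tetrahydro-β,β-caroten-8-one (all-E), via ylide 22 (not isolated), via (11Z)-isomer 23 (not isolated)
Conditions: 21 (1.3 equiv), NaN(SiMe3)2 (1.2 equiv), THF, −78 °C; then 10, −78 to −20 °C; pH 7 buffer; then EtOAc/heptane, 60 °C, dark, argon
Reagents that add atoms: none
Why: Wittig olefination with a highly delocalised, weakly basic polyenyl ylide: its conjugate acid 21 is a much stronger acid than the C7 methylene of 10, so enolisation and loss of the epoxide oxygen are uphill, and the formyl group is the only unhindered electrophile. The C11=C12 bond forms as an E/Z mixture and the hindered 11Z isomer 23 (H10 against the C13 methyl) should revert to all-E on gentle warming, which leaves the 9'E enyne bond alone.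

## Compound list

1 | (4R,6R)-4-hydroxy-2,2,6-trimethylcyclohexan-1-one (actinol) | O[C@@H]1C[C@@H](C)C(=O)C(C)(C)C1 | starting material
2 | (4R,6R)-2,2,6-trimethyl-4-(triethylsilyloxy)cyclohexan-1-one | CC[Si](CC)(CC)O[C@@H]1C[C@@H](C)C(=O)C(C)(C)C1 | intermediate
3 | (4R)-2,6,6-trimethyl-4-(triethylsilyloxy)cyclohex-1-en-1-yl trifluoromethanesulfonate | CC[Si](CC)(CC)O[C@@H]1CC(C)=C(OS(=O)(=O)C(F)(F)F)C(C)(C)C1 | intermediate
4 | (2Z)-3-methylpent-2-en-4-yn-1-ol | C#C/C(C)=C\CO | starting material
5 | (2Z)-3-methyl-5-[(4R)-2,6,6-trimethyl-4-(triethylsilyloxy)cyclohex-1-en-1-yl]pent-2-en-4-yn-1-ol | CC[Si](CC)(CC)O[C@@H]1CC(C)=C(C#C/C(C)=C\CO)C(C)(C)C1 | intermediate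
6 | triethyl({(1R)-3,5,5-trimethyl-4-[(Z)-(3-methylfuran-2(5H)-ylidene)methyl]cyclohex-3-en-1-yl}oxy)silane | CC[Si](CC)(CC)O[C@@H]1CC(C)=C(/C=C2\OCC=C2C)C(C)(C)C1 | intermediate
7 | triethyl({(1R)-3,5,5-trimethyl-4-[(3-methylfuran-2-yl)methyl]cyclohex-3-en-1-yl}oxy)silane | CC[Si](CC)(CC)O[C@@H]1CC(C)=C(Cc2occc2C)C(C)(C)C1 | intermediate
8 | (2Z)-3-methyl-4-oxo-5-[(1S,4S,6R)-2,2,6-trimethyl-4-(triethylsilyloxy)-7-oxabicyclo[4.1.0]heptan-1-yl]pent-2-enal | O=C/C=C(/C)C(=O)C[C@@]12O[C@]1(C)C[C@@H](O[Si](CC)(CC)CC)CC2(C)C | intermediate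
9 | (2E)-3-methyl-4-oxo-5-[(1S,4S,6R)-2,2,6-trimethyl-4-(triethylsilyloxy)-7-oxabicyclo[4.1.0]heptan-1-yl]pent-2-enal | O=C/C=C(\C)C(=O)C[C@@]12O[C@]1(C)C[C@@H](O[Si](CC)(CC)CC)CC2(C)C | intermediate
10 | (2E)-5-[(1S,4S,6R)-4-hydroxy-2,2,6-trimethyl-7-oxabicyclo[4.1.0]heptan-1-yl]-3-methyl-4-oxopent-2-enal | O=C/C=C(\C)C(=O)C[C@@]12O[C@]1(C)C[C@@H](O)CC2(C)C | intermediate
11 | (4R)-4-hydroxy-2,6,6-trimethylcyclohex-1-en-1-yl trifluoromethanesulfonate | O[C@@H]1CC(C)=C(OS(=O)(=O)C(F)(F)F)C(C)(C)C1 | intermediate
12 | (4R)-4-acetoxy-2,6,6-trimethylcyclohex-1-en-1-yl trifluoromethanesulfonate | CC(=O)O[C@@H]1CC(C)=C(OS(=O)(=O)C(F)(F)F)C(C)(C)C1 | intermediate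
13 | (2E)-3-methylpent-2-en-4-yn-1-ol | C#C/C(C)=C/CO | starting material
14 | (1R)-4-[(3E)-5-hydroxy-3-methylpent-3-en-1-yn-1-yl]-3,5,5-trimethylcyclohex-3-en-1-yl acetate | CC(=O)O[C@@H]1CC(C)=C(C#C/C(C)=C/CO)C(C)(C)C1 | intermediate
15 | {(2E)-5-[(4R)-4-acetoxy-2,6,6-trimethylcyclohex-1-en-1-yl]-3-methylpent-2-en-4-yn-1-yl}triphenylphosphonium bromide | CC(=O)O[C@@H]1CC(C)=C(C#C/C(C)=C/C[P+](c2ccccc2)(c2ccccc2)c2ccccc2)C(C)(C)C1.[Br-] | intermediate
16 | (2E,4E,6E)-2,7-dimethylocta-2,4,6-trienedial | O=C/C(C)=C/C=C/C=C(\C)C=O | starting material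
17 | ylide of 15, (1R)-3,5,5-trimethyl-4-[(3E)-3-methyl-5-(triphenyl-λ5-phosphanylidene)pent-3-en-1-yn-1-yl]cyclohex-3-en-1-yl acetate | CC(=O)O[C@@H]1CC(C)=C(C#C/C(C)=C/C=P(c2ccccc2)(c2ccccc2)c2ccccc2)C(C)(C)C1 | intermediate
18 | (5Z) isomer of 19 (Z at C11'=C12', all other double bonds E) | CC(=O)O[C@@H]1CC(C)=C(C#C/C(C)=C/C=C\C(C)=C\C=C\C=C(/C)C=O)C(C)(C)C1 | intermediate
19 | (1R)-3,5,5-trimethyl-4-[(3E,5E,7E,9E,11E)-3,7,12-trimethyl-13-oxotrideca-3,5,7,9,11-pentaen-1-yn-1-yl]cyclohex-3-en-1-yl acetate | CC(=O)O[C@@H]1CC(C)=C(C#C/C(C)=C/C=C/C(C)=C/C=C/C=C(\C)C=O)C(C)(C)C1 | intermediate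
20 | (1R)-4-[(3E,5E,7E,9E,11E)-13-hydroxy-3,7,12-trimethyltrideca-3,5,7,9,11-pentaen-1-yn-1-yl]-3,5,5-trimethylcyclohex-3-en-1-yl acetate | CC(=O)O[C@@H]1CC(C)=C(C#C/C(C)=C/C=C/C(C)=C/C=C/C=C(\C)CO)C(C)(C)C1 | intermediate
21 | {(2E,4E,6E,8E,10E)-13-[(4R)-4-acetoxy-2,6,6-trimethylcyclohex-1-en-1-yl]-2,7,11-trimethyltrideca-2,4,6,8,10-pentaen-12-yn-1-yl}triphenylphosphonium bromide | CC(=O)O[C@@H]1CC(C)=C(C#C/C(C)=C/C=C/C(C)=C/C=C/C=C(\C)C[P+](c2ccccc2)(c2ccccc2)c2ccccc2)C(C)(C)C1.[Br-] | intermediate
22 | ylide of 21 (all-E polyenylidene triphenylphosphorane) | CC(=O)O[C@@H]1CC(C)=C(C#C/C(C)=C/C=C/C(C)=C/C=C/C=C(\C)C=P(c2ccccc2)(c2ccccc2)c2ccccc2)C(C)(C)C1 | intermediate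
23 | (11Z) isomer of 24 | CC(=O)O[C@@H]1CC(C)=C(C#C/C(C)=C/C=C/C(C)=C/C=C/C=C(C)/C=C\C=C(/C)C(=O)C[C@@]23O[C@]2(C)C[C@@H](O)CC3(C)C)C(C)(C)C1 | intermediate
24 | (3S,5R,6S,3'R)-3'-acetoxy-5,6-epoxy-3-hydroxy-7',8'-didehydro-5,6,7,8-tetrahydro-β,β-caroten-8-one, all-E | CC(=O)O[C@@H]1CC(C)=C(C#C/C(C)=C/C=C/C(C)=C/C=C/C=C(C)/C=C/C=C(\C)C(=O)C[C@@]23O[C@]2(C)C[C@@H](O)CC3(C)C)C(C)(C)C1 | target

## Step count and risks

Total step count: 13. Longest linear sequence: 9 steps (1, 2, 7, 8, 9, 10, 11, 12, 13).

**Step 5 (key step).**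
- Most likely failure: insufficient facial discrimination at C5=C6. The bias from a homoallylic silyloxy group is only moderate, so a substantial share of syn epoxide may form. A lesser risk is further oxidation of the formyl group if excess oxidant is left to warm.
- Fallback (from 7, rejoining at 10): the C3 hydroxyl itself delivers the oxygen after a temporary inversion.
  - Bu4NF gives the (1R)-furyl alcohol F1.
  - A Mitsunobu reaction (4-nitrobenzoic acid, PPh3, diisopropyl azodicarboxylate) gives the inverted (1S)-4-nitrobenzoate F2, and K2CO3/MeOH gives the (1S)-alcohol F3.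
  - VO(acac)2/t-BuOOH epoxidises C5=C6 syn to this homoallylic hydroxyl, which is the face the target requires, to give the syn epoxy alcohol F4. The alkene is bound to vanadium through the hydroxyl and should react well ahead of the furan.
  - A second Mitsunobu inversion gives the 4-nitrobenzoate F5, and methanolysis gives the anti epoxy alcohol F6.
  - One equivalent of dimethyldioxirane followed by pyridine opens the furan and returns to the route at 10.

**Step 13.**
- Most likely failure: deprotonation at C7 by the ylide or by traces of amide base, with expulsion of the epoxide oxygen, or conjugate addition of the ylide to the enedione instead of carbonyl addition.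
- Fallback (from 9, rejoining at 24): the ketone is masked as a carbinol during the olefination.
  - NaBH4/CeCl3·7H2O reduces both carbonyl groups to the C8,C11-diol F7 (both C8 epimers).
  - TEMPO/PhI(OAc)2 oxidises only the primary allylic alcohol, giving the hydroxy enal F8.
  - Wittig reaction with ylide 22 gives the C40 8-ol F9.
  - MnO2 oxidises the allylic C8 carbinol to the silyl-protected ketone F10.
  - HF·pyridine/pyridine removes the silyl group to give 24.

**Step 4.**
- Most likely failure: sluggish cyclisation of the internal alkyne flanked by the tetrasubstituted ring carbon, or protonation of 6 at C5 instead of C7, which moves the ring double bond to the exocyclic position.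
- Fallback (from 3, rejoining at 7): the furan is brought in preformed.
  - Pd(OAc)2/PPh3, CO, MeOH, Et3N gives the methyl ester F11.
  - i-Bu2AlH gives the allylic alcohol F12.
  - CBr4/PPh3 gives the allylic bromide F13.
  - 2-Lithio-3-methylfuran F14 (from purchased 2-bromo-3-methylfuran and n-BuLi, THF, −78 °C, 10 mol % CuI) is alkylated at the primary carbon of F13, the tetrasubstituted terminus being too hindered for SN2' attack, to give 7.

**Step 10.**
- Most likely failure: condensation at both formyl groups of 16, since the two ends are identical and the selectivity for the first rests only on stoichiometry and on the lower reactivity of the product.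
- Fallback (from 16, rejoining at 19): one end is protected.
  - HC(OMe)3 (1 equiv), pyridinium p-toluenesulfonate, MeOH gives the mono(dimethyl acetal) F15 after separation from 16 and the bis-acetal.
  - Wittig reaction with ylide 17 gives the C25 dimethyl acetal F16.
  - Pyridinium p-toluenesulfonate in acetone/water hydrolyses it to 19.

## Further compounds

F1 | step 5 | (1R)-3,5,5-trimethyl-4-[(3-methylfuran-2-yl)methyl]cyclohex-3-en-1-ol | O[C@@H]1CC(C)=C(Cc2occc2C)C(C)(C)C1
F2 | step 5 | (1S)-3,5,5-trimethyl-4-[(3-methylfuran-2-yl)methyl]cyclohex-3-en-1-yl 4-nitrobenzoate | O=C(O[C@H]1CC(C)=C(Cc2occc2C)C(C)(C)C1)c1ccc(cc1)[N+](=O)[O-]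
F3 | step 5 | (1S)-3,5,5-trimethyl-4-[(3-methylfuran-2-yl)methyl]cyclohex-3-en-1-ol | O[C@H]1CC(C)=C(Cc2occc2C)C(C)(C)C1
F4 | step 5 | (1S,4R,6R)-2,2,6-trimethyl-1-[(3-methylfuran-2-yl)methyl]-7-oxabicyclo[4.1.0]heptan-4-ol (syn epoxy alcohol) | Cc1ccoc1C[C@@]12O[C@]1(C)C[C@H](O)CC2(C)C
F5 | step 5 | (1S,4S,6R)-2,2,6-trimethyl-1-[(3-methylfuran-2-yl)methyl]-7-oxabicyclo[4.1.0]heptan-4-yl 4-nitrobenzoate | Cc1ccoc1C[C@@]12O[C@]1(C)C[C@@H](OC(=O)c1ccc(cc1)[N+](=O)[O-])CC2(C)C
F6 | step 5 | (1S,4S,6R)-2,2,6-trimethyl-1-[(3-methylfuran-2-yl)methyl]-7-oxabicyclo[4.1.0]heptan-4-ol (anti epoxy alcohol) | Cc1ccoc1C[C@@]12O[C@]1(C)C[C@@H](O)CC2(C)C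
F7 | step 13 | (3E)-3-methyl-1-[(1S,4S,6R)-2,2,6-trimethyl-4-(triethylsilyloxy)-7-oxabicyclo[4.1.0]heptan-1-yl]pent-3-ene-2,5-diol (both C2 epimers) | OC/C=C(\C)C(O)C[C@@]12O[C@]1(C)C[C@@H](O[Si](CC)(CC)CC)CC2(C)C
F8 | step 13 | (2E)-4-hydroxy-3-methyl-5-[(1S,4S,6R)-2,2,6-trimethyl-4-(triethylsilyloxy)-7-oxabicyclo[4.1.0]heptan-1-yl]pent-2-enal (both C4 epimers) | O=C/C=C(\C)C(O)C[C@@]12O[C@]1(C)C[C@@H](O[Si](CC)(CC)CC)CC2(C)C
F9 | step 13 | 8-hydroxy-8-deoxo analogue of 24 with the C3 hydroxyl as triethylsilyl ether (both C8 epimers) | CC(=O)O[C@@H]1CC(C)=C(C#C/C(C)=C/C=C/C(C)=C/C=C/C=C(C)/C=C/C=C(\C)C(O)C[C@@]23O[C@]2(C)C[C@@H](O[Si](CC)(CC)CC)CC3(C)C)C(C)(C)C1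
F10 | step 13 | 3-O-triethylsilyl ether of 24 | CC(=O)O[C@@H]1CC(C)=C(C#C/C(C)=C/C=C/C(C)=C/C=C/C=C(C)/C=C/C=C(\C)C(=O)C[C@@]23O[C@]2(C)C[C@@H](O[Si](CC)(CC)CC)CC3(C)C)C(C)(C)C1
F11 | step 4 | methyl (4R)-2,6,6-trimethyl-4-(triethylsilyloxy)cyclohex-1-ene-1-carboxylate | CC[Si](CC)(CC)O[C@@H]1CC(C)=C(C(=O)OC)C(C)(C)C1
F12 | step 4 | [(4R)-2,6,6-trimethyl-4-(triethylsilyloxy)cyclohex-1-en-1-yl]methanol | CC[Si](CC)(CC)O[C@@H]1CC(C)=C(CO)C(C)(C)C1
F13 | step 4 | {[(1R)-4-(bromomethyl)-3,5,5-trimethylcyclohex-3-en-1-yl]oxy}triethylsilane | CC[Si](CC)(CC)O[C@@H]1CC(C)=C(CBr)C(C)(C)C1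
F14 | step 4 | 2-lithio-3-methylfuran | [Li]c1occc1C
F15 | step 10 | (2E,4E,6E)-8,8-dimethoxy-2,7-dimethylocta-2,4,6-trienal | COC(OC)/C(C)=C/C=C/C=C(\C)C=O
F16 | step 10 | dimethyl acetal of 19 | CC(=O)O[C@@H]1CC(C)=C(C#C/C(C)=C/C=C/C(C)=C/C=C/C=C(\C)C(OC)OC)C(C)(C)C1
A1 | alternative 1 | [(1R,4S,6R)-4-(tert-butyldimethylsilyloxy)-2,2,6-trimethyl-7-oxabicyclo[4.1.0]heptan-1-yl]methanol | OC[C@@]12O[C@]1(C)C[C@@H](O[Si](C)(C)C(C)(C)C)CC2(C)C
A2 | alternative 1 | 8-hydroxy-8-deoxo analogue of 24 (both C8 epimers) | CC(=O)O[C@@H]1CC(C)=C(C#C/C(C)=C/C=C/C(C)=C/C=C/C=C(C)/C=C/C=C(\C)C(O)C[C@@]23O[C@]2(C)C[C@@H](O)CC3(C)C)C(C)(C)C1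
A3 | alternative 2 | 7,8-didehydro-8-deoxo analogue of 24 (5,6-epoxy-7,8,7',8'-tetradehydro diyne, ring configurations as in 24) | CC(=O)O[C@@H]1CC(C)=C(C#C/C(C)=C/C=C/C(C)=C/C=C/C=C(C)/C=C/C=C(\C)C#C[C@@]23O[C@]2(C)C[C@@H](O)CC3(C)C)C(C)(C)C1
A4 | alternative 3 | N-methoxy-N-methyl-2-[(1S,4S,6R)-4-(tert-butyldimethylsilyloxy)-2,2,6-trimethyl-7-oxabicyclo[4.1.0]heptan-1-yl]acetamide | CON(C)C(=O)C[C@@]12O[C@]1(C)C[C@@H](O[Si](C)(C)C(C)(C)C)CC2(C)C
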